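## Structural features

Aikupikoxide D is a monocyclic 3,6,6-trisubstituted 1,2-dioxane (ring atoms O1, O2, C3, C4, C5, C6). C3 carries a 1-(methoxycarbonyl)ethyl group (ester carbon C1, methyl-bearing C2). C6 carries a methyl group and the chain C7–C14, in which the C9 ketone is conjugated with a C10 methylidene group and C14 is a dimethylcarbinol.

There are three stereocentres. Exocyclic C2 and ring C3 are contiguous; quaternary C6 lies 1,4 to C3 across the ring, with the two long substituents at C3 and C6 cis. A CIP analysis of the target gives 2S,3S,6R.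

The fragile groups are:
- the O–O bond, which does not tolerate low-valent metals, phosphines, hydrogenation catalysts or hard carbanions;
- the β-peroxy ester, where base can expel O2 from C3 by E1cB or cleave the ring through loss of the C3 hydrogen;
- the α-methylidene ketone, a reactive Michael acceptor.

The real difficulty is closing the peroxide ring while fixing C3 relative both to C2 and to the remote quaternary C6, since no general asymmetric C–O–O bond construction exists. The key step exploits the unit C1(=O)–C2(CH3)–C3(–O2), a β-oxy acid. Written as a cis-β-lactone (ring O–C3–C2–C1), it stores C2 and C3 from an aldol-type C–C bond formation and offers C3 as a strained alkyl electrophile to the peroxide oxygen held on C6.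

## Logic of the disconnections

23 ⇒ 22. The exocyclic C10=CH2 bond is cut first, back to formaldehyde and the C10 phosphonate 22. The enone is the most reactive group and should appear last; the phosphonate also fixes on which side of the C9 ketone the methylidene is placed. The forward olefination must use a base too weak to touch the β-peroxy ester.

22 ⇒ 21 ⇒ 13 + 20. The C7–C8 bond is cut as a C7=C8 alkene into 13 and 20. This delivers C8–C14 in one piece, with the C9 ketone and the C10 phosphonate already in place, and it requires no external base and no carbanion near the peroxide. The demands are an olefination at a neopentyl-type α-peroxy aldehyde and a reduction of C7=C8 that leaves O–O intact. The C14 hydroxyl is carried free, since a tertiary alcohol is inert in every later step; this removes a protection and a deprotection.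

20 ⇒ 18 ⇒ 16 + 17, and 16 ⇒ 15 ⇒ 14. The C8–P bond, the C9–C10 bond, the two C14–methyl bonds and the C10–P bond are cut in turn. The branch then reduces to 14, 17, triethyl phosphite and a methyl Grignard reagent. The acylation must stop at the ketone, and the phosphonium centre must be deprotonated in preference to the phosphonate carbon.

13 ⇒ 12 ⇒ 11. The aldehyde carbon C7 is traced back to a C7–C8 glycol (C8 is excised as formaldehyde) and the ester methyl to the free acid. Both operations are oxidative or neutral and therefore suit the peroxide. The diol of 11 is exactly what an epoxy alcohol leaves behind.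

11 ⇒ 10. The O2–C3 bond is cut, which opens the dioxane and reconnects C3 to the C1 carboxyl oxygen as a β-lactone. This is the strategic simplification: the ring, the C3 configuration and the free C1 acid all arise together. 10 carries no protecting group. The forward step must be an SN2 at C3 with inversion, so the lactone carbon must be R and the lactone cis, and only the hydroperoxide may be ionised.

10 ⇒ 9. The O1–C6 bond is cut back to a 2,3-epoxy alcohol. Opening at the tertiary carbon with inversion converts the (S)-epoxide carbon into (6R) and releases the C7–C8 diol. The hydroperoxide is thus made only one step before it is consumed. The diol is left free, because ketalisation next to a hydroperoxide would give a 1,2,4-trioxane.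

9 ⇒ 8 ⇒ 5 + 6. After the silyl ether is put back, the lactone is cut across C2–C3 and O–C1 into 5 and the ketene derived from 6. A catalytic, reagent-controlled cyclocondensation sets C2 and C3 as a cis pair in one C–C bond-forming step. The catalyst must override the remote epoxide, and the epoxide must survive a lithium Lewis acid at low temperature.

5 ⇒ 3 ⇒ 2 ⇒ 1. The aldehyde carbon C3 is the inner carbon of the distal alkene of 1, and the epoxide is the product of Sharpless epoxidation of 1 itself. Epoxidising first has two advantages. The cleavage then meets only one alkene, and the β-lactone never sees Ti(OiPr)4 and tert-butyl hydroperoxide.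

Stereochemical check, atom by atom:
- The (2S,3S)-epoxide requires L-(+)-diethyl tartrate.
- Inversion at C6 in step 6 gives 6R.
- The lactone must be (3S,4R), which is cis.
- Inversion at C3 in step 7 gives 3S; C2 is carried through unchanged as S.

## Other disconnections considered

Alternative 1: The two C–O bonds O2–C3 and O1–C6 are cut together after a C4=C5 double bond is added. This leads to the (3E,5E)-diene A1, with C1 held as a silyl ether and C9 as a dimethyl acetal.
- Forward step: sensitised photo-oxygenation, in which singlet oxygen adds suprafacially across C3 and C6 to give the 3,6-dihydro-1,2-dioxine A2; diimide then saturates C4=C5.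
- In its favour: ring and both C–O bonds form in one operation from an acyclic diene made by ordinary olefination. No hydroperoxide is handled. The E,E geometry translates by the mechanism itself into the cis relation of the C3 and C6 chains. This cycloaddition is a well-established reaction type, and on that point the alternative is better than the chosen plan.
- Against it: the face of the diene is chosen only by the exocyclic C2 centre, which should give weak induction, so a pair of cis adducts differing relative to C2 is expected. The C5=C6 terminus is trisubstituted with allylic hydrogens on the C6 methyl and on C7, so the ene reaction competes. The s-cis conformer needed for [4+2] is disfavoured by the inward C6 methyl. C1 must be carried in reduced form and later deprotected, oxidised twice and esterified in the presence of the peroxide.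
- Comparison: the chosen plan sets each stereocentre by a separate reagent-controlled or stereospecific event. Alternative 1 sets the C3/C6 relation well and the C2/C3 relation poorly. Both plans need one diimide step, so they are equal there. In step count the alternative is about equal up to the ring and longer afterwards.

Alternative 2: The O1–C6 bond is cut with the roles reversed, so that the hydroperoxide sits on C3 (masked as a 2-methoxyprop-2-yl perketal) and C6–C7 is a Sharpless epoxide, as in A3.
- Forward step: mild acid unmasks the hydroperoxide, which opens the epoxide at the tertiary carbon in a 6-exo mode with inversion at C6 to give the dioxane diol A4.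
- In its favour: closure of 1,2-dioxanes by a pendant hydroperoxide on an epoxide is an established reaction type, so the ring closure is better precedented than step 7. Ring size and electronic preference point to the same carbon. A4 carries the same diol handle as 11, so the endgame is shared.
- Against it: it presupposes a configurationally defined secondary hydroperoxide at C3 next to C2. No reliable stereoselective way to install this exists: displacement of a secondary sulfonate by H2O2 suffers from elimination, and radical hydroperoxysilylation is not stereoselective. The masked peroxide must also survive the epoxidation. C1 is again in the wrong oxidation state, which adds three to four late steps.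
- Comparison: the chosen plan reverses the polarity. The peroxide is introduced at the tertiary carbon by a stereospecific intermolecular epoxide opening, and the C3–O stereochemistry is derived from a catalytic C–C bond formation. The risk of partial ionisation at C6 under acid is the same in both plans. Alternative 2 wins on precedent for the closure; the chosen plan wins on stereocontrol at C3 and on length.

Alternative 3: The C4=C5 bond is cut (ring-closing metathesis in reverse) to the acyclic bis-allylic dialkyl peroxide A5.
- Forward step: the second-generation Grubbs catalyst joins the two vinyl groups to give the dihydrodioxine A6; diimide follows.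
- In its favour: a C–C rather than a C–O bond closes the ring, and no stereocentre is touched in the closure. The methyl ester and the C7–C9 chain are already at their final oxidation levels, so no glycol cleavage or olefination is needed afterwards. In post-cyclisation step economy the alternative is better.
- Against it: all the difficulty moves into A5. A tertiary allylic peroxide oxygen on a stereogenic quaternary carbon must be joined intermolecularly, with clean inversion, to a secondary allylic carbon β to an ester. SN2′ attack, E1cB loss of the leaving group and the low nucleophilicity of a hindered peroxide anion all work against this, and the enantiopure tertiary allylic peroxide half has no direct asymmetric origin. Ruthenium alkylidenes and their divalent ruthenium decomposition products may also cleave or isomerise allylic peroxides, and one alkene sits on a quaternary carbon.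
- Comparison: the uncertainty of the ring closure is about equal to that of step 7. The chosen plan has a defined origin for all three stereocentres, which A5 lacks.

Key step: step 7

Assumption: O-trimethylsilylquinidine is taken to give the (3S,4R)-cis-β-lactone; if the sense is the opposite, the pseudo-enantiomeric O-trimethylsilylquinine replaces it.

Remark on handling: compounds 10–13 and 21–23 are peroxides. They are to be kept in dilute solution, concentrated cold behind a shield, and kept away from metal salts and reductants.

## Route

Step 1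
Reactants: 1 geraniol, (2E)-3,7-dimethylocta-2,6-dien-1-ol
Product: 2 [(2S,3S)-3-methyl-3-(4-methylpent-3-en-1-yl)oxiran-2-yl]methanol
Conditions: Ti(OiPr)4 (5 mol%), L-(+)-diethyl tartrate (7 mol%), t-BuOOH, 4 Å MS, CH2Cl2, −20 °C
Reagents that add atoms: tert-butyl hydroperoxide, CC(C)(C)OO
Why: Sharpless asymmetric epoxidation; the L-(+)-tartrate ligand delivers oxygen to the face of the allylic alcohol that gives the (2S,3S)-epoxide, while the distal alkene, having no directing hydroxyl, is not touched. This fixes C6 (S here, R after the inversion of step 6) and C7.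

Step 2
Reactants: 2 [(2S,3S)-3-methyl-3-(4-methylpent-3-en-1-yl)oxiran-2-yl]methanol
Product: 3 tert-butyldimethyl{[(2S,3S)-3-methyl-3-(4-methylpent-3-en-1-yl)oxiran-2-yl]methoxy}silane
Conditions: TBSCl, imidazole, CH2Cl2, 0 °C → rt
Reagents that add atoms: tert-butyldimethylsilyl chloride, CC(C)(C)[Si](C)(C)Cl
Why: Routine silylation of a primary alcohol; the ether shields the hydroxyl from the acid chloride and amine base of step 4.

Step 3
Reactants: 3 tert-butyldimethyl{[(2S,3S)-3-methyl-3-(4-methylpent-3-en-1-yl)oxiran-2-yl]methoxy}silane
Product: 5 3-[(2S,3S)-3-{[(tert-butyldimethylsilyl)oxy]methyl}-2-methyloxiran-2-yl]propanal, via secondary ozonide 4 (not isolated)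
Conditions: O3, CH2Cl2, −78 °C; then Me2S, −78 °C → rt
Reagents that add atoms: ozone, [O-][O+]=O
Why: Ozonolysis with reductive work-up; only one alkene is left, and epoxides and silyl ethers are inert to ozone, so no chemoselectivity has to be managed.

Step 4
Reactants: 5 3-[(2S,3S)-3-{[(tert-butyldimethylsilyl)oxy]methyl}-2-methyloxiran-2-yl]propanal; 6 propanoyl chloride
Product: 8 (3S,4R)-4-{2-[(2S,3S)-3-{[(tert-butyldimethylsilyl)oxy]methyl}-2-methyloxiran-2-yl]ethyl}-3-methyloxetan-2-one, via methylketene 7 (not isolated)
Conditions: O-trimethylsilylquinidine (10 mol%), LiClO4, i-Pr2NEt, CH2Cl2/Et2O, −78 °C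
Reagents that add atoms: none
Why: Cinchona-alkaloid/LiClO4-catalysed acyl halide–aldehyde cyclocondensation (formal ketene–aldehyde [2+2] through a chiral ammonium enolate in a closed lithium-bridged transition state), which gives cis-3,4-disubstituted β-lactones. The catalyst sets C2 (S) and the lactone carbon C3 (R); the remote epoxide should have little influence, and any minor isomer is a separable diastereomer.

Step 5
Reactants: 8 (3S,4R)-4-{2-[(2S,3S)-3-{[(tert-butyldimethylsilyl)oxy]methyl}-2-methyloxiran-2-yl]ethyl}-3-methyloxetan-2-one
Product: 9 (3S,4R)-4-{2-[(2S,3S)-3-(hydroxymethyl)-2-methyloxiran-2-yl]ethyl}-3-methyloxetan-2-one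
Conditions: Bu4NF, AcOH (1:1), THF, 0 °C
Reagents that add atoms: none
Why: Fluoride desilylation buffered with acetic acid, so that no free alkoxide is present to open the lactone at the acyl carbon or to trigger a Payne rearrangement of the epoxy alcohol.

Step 6
Reactants: 9 (3S,4R)-4-{2-[(2S,3S)-3-(hydroxymethyl)-2-methyloxiran-2-yl]ethyl}-3-methyloxetan-2-one
Product: 10 (3S,4R)-4-[(3R,4S)-3-hydroperoxy-4,5-dihydroxy-3-methylpentyl]-3-methyloxetan-2-one
Conditions: H2O2 (anhydrous, in Et2O), H3PMo12O40 (5 mol%), Et2O, 0 °C → rt
Reagents that add atoms: hydrogen peroxide, OO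
Why: Heteropolyacid-catalysed perhydrolysis of an epoxide: H2O2 attacks the activated epoxide at the more substituted carbon C6 from the rear (borderline SN2, inversion), while C7 is deactivated by the neighbouring CH2OH. The (2S,3S)-epoxide therefore gives 6R,7S, and neutral H2O2 under mild acid should leave the lactone closed.

Step 7
Reactants: 10 (3S,4R)-4-[(3R,4S)-3-hydroperoxy-4,5-dihydroxy-3-methylpentyl]-3-methyloxetan-2-one
Product: 11 (2S)-2-[(3S,6R)-6-[(1S)-1,2-dihydroxyethyl]-6-methyl-1,2-dioxan-3-yl]propanoic acid
Conditions: Cs2CO3 (1.0 equiv), DMF (0.01 M), 0 °C → rt; then 1 M HCl to pH 3, 0 °C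
Reagents that add atoms: none
Why: Proposed new method: one equivalent of Cs2CO3 removes the hydroperoxide proton, and the terminal peroxide oxygen attacks C3 from the side opposite the lactone oxygen, breaking the alkyl C3–O bond and releasing the four-ring strain as the C1 carboxylate. The closest known reaction types are the alkyl–oxygen SN2 opening of β-lactones by soft anionic nucleophiles with inversion, and the base-mediated intramolecular displacement of sulfonates by hydroperoxides to give 1,2-dioxanes; the pairing of a peroxide nucleophile with a β-lactone electrophile is the untested element. The 1,2-dioxane closes in a 6-exo-tet mode, the departing oxygen lying outside the new ring. The single new stereocentre C3 is controlled by stereospecific inversion of the (R)-lactone carbon installed in step 4, which turns the 2,3-syn lactone into the 2,3-anti array of the target; C2 and C6 are spectators. Alkyl- over acyl-oxygen cleavage is secured by the tether, because attack at C1 would need an eight-membered transition state. Peroxide over hydroxyl participation is secured by the weak base in stoichiometric amount, which ionises only the far more acidic hydroperoxide, whose anion also profits from the alpha effect. High dilution in a dipolar aprotic solvent disfavours intermolecular acyl attack, and the carboxylate formed has no acidic α-hydrogen, so it cannot expel the new β-peroxide.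

Step 8
Reactants: 11 (2S)-2-[(3S,6R)-6-[(1S)-1,2-dihydroxyethyl]-6-methyl-1,2-dioxan-3-yl]propanoic acid
Product: 12 methyl (2S)-2-[(3S,6R)-6-[(1S)-1,2-dihydroxyethyl]-6-methyl-1,2-dioxan-3-yl]propanoate
Conditions: Me3SiCHN2, PhMe/MeOH, 0 °C
Reagents that add atoms: trimethylsilyldiazomethane, C[Si](C)(C)C=[N+]=[N-]
Why: Esterification by a diazoalkane: the acid protonates the reagent, methanol removes silicon, and the carboxylate is methylated with loss of N2. No base is present, so the β-peroxy acid is not exposed to E1cB conditions.

Step 9
Reactants: 12 methyl (2S)-2-[(3S,6R)-6-[(1S)-1,2-dihydroxyethyl]-6-methyl-1,2-dioxan-3-yl]propanoate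
Product: 13 methyl (2S)-2-[(3S,6R)-6-formyl-6-methyl-1,2-dioxan-3-yl]propanoate
Conditions: NaIO4, THF/pH 7 buffer, 0 °C
Reagents that add atoms: none
Why: Malaprade glycol cleavage through a cyclic periodate ester; an oxidant cannot harm the O–O bond. The aldehyde formed sits on a quaternary carbon and so can neither enolise nor epimerise.

Step 10
Reactants: 14 ethyl 5-bromopentanoate
Product: 15 ethyl 5-(diethoxyphosphoryl)pentanoate
Conditions: P(OEt)3, neat, 150 °C (EtBr distilled off)
Reagents that add atoms: triethyl phosphite, CCOP(OCC)OCC
Why: Michaelis–Arbuzov reaction of a primary bromide; the ester is inert.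

Step 11
Reactants: 15 ethyl 5-(diethoxyphosphoryl)pentanoate
Product: 16 diethyl (5-hydroxy-5-methylhexyl)phosphonate
Conditions: MeMgBr (2.5 equiv), THF, −20 → 0 °C; aq. NH4Cl
Reagents that add atoms: methylmagnesium bromide, C[Mg]Br
Why: Double Grignard addition to the ester gives the dimethylcarbinol (C14); dialkyl phosphonates do not react with MeMgBr at or below 0 °C.

Step 12
Reactants: 16 diethyl (5-hydroxy-5-methylhexyl)phosphonate; 17 2-chloro-N-methoxy-N-methylacetamide
Product: 18 diethyl (1-chloro-7-hydroxy-7-methyl-2-oxooctan-3-yl)phosphonate (racemic)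
Conditions: n-BuLi (2.1 equiv), THF, −78 °C; then 17, −78 → −40 °C; aq. NH4Cl
Reagents that add atoms: none
Why: Acylation of an α-lithiated phosphonate by a Weinreb amide; the first equivalent of base is consumed by the hydroxyl. The chelated tetrahedral intermediate survives until work-up, which prevents over-addition and proton transfer to the acidic product.

Step 13
Reactants: 18 diethyl (1-chloro-7-hydroxy-7-methyl-2-oxooctan-3-yl)phosphonate (racemic)
Product: 20 diethyl [7-hydroxy-7-methyl-2-oxo-1-(triphenyl-λ5-phosphanylidene)octan-3-yl]phosphonate (racemic), via phosphonium chloride 19 (not isolated)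
Conditions: PPh3, PhMe, 60 °C; then aq. Na2CO3, CH2Cl2, rt
Reagents that add atoms: triphenylphosphine, c1ccc(cc1)P(c1ccccc1)c1ccccc1
Why: SN2 quaternisation of PPh3 by the primary α-chloro ketone, then deprotonation of the acylmethyl phosphonium salt, which is far more acidic than the phosphonate α-carbon. Carbonate therefore gives only the stabilised ylide.

Step 14
Reactants: 13 methyl (2S)-2-[(3S,6R)-6-formyl-6-methyl-1,2-dioxan-3-yl]propanoate; 20 diethyl [7-hydroxy-7-methyl-2-oxo-1-(triphenyl-λ5-phosphanylidene)octan-3-yl]phosphonate (racemic)
Product: 21 methyl (2S)-2-[(3S,6R)-6-[(1E)-4-(diethoxyphosphoryl)-8-hydroxy-8-methyl-3-oxonon-1-en-1-yl]-6-methyl-1,2-dioxan-3-yl]propanoate (both epimers at the phosphonate carbon)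
Conditions: PhMe, 70 °C
Reagents that add atoms: none
Why: Wittig olefination with an acyl-stabilised ylide, E-selective and run without external base, so the β-peroxy ester is not endangered. Only the ylide end is nucleophilic, and the phosphonate end is kept for step 16; the aldehyde is activated by the α-oxygen.

Step 15
Reactants: 21 methyl (2S)-2-[(3S,6R)-6-[(1E)-4-(diethoxyphosphoryl)-8-hydroxy-8-methyl-3-oxonon-1-en-1-yl]-6-methyl-1,2-dioxan-3-yl]propanoate (both epimers at the phosphonate carbon)
Product: 22 methyl (2S)-2-[(3S,6R)-6-[4-(diethoxyphosphoryl)-8-hydroxy-8-methyl-3-oxononyl]-6-methyl-1,2-dioxan-3-yl]propanoate (both epimers at the phosphonate carbon)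
Conditions: KO2CN=NCO2K (excess, in portions), AcOH, MeOH/CH2Cl2, 0 °C → rt
Reagents that add atoms: none
Why: Diimide reduction: concerted syn transfer of two hydrogens to the C7=C8 bond. This reductant does not cleave O–O bonds and leaves ketone, ester and phosphonate untouched.

Step 16
Reactants: 22 methyl (2S)-2-[(3S,6R)-6-[4-(diethoxyphosphoryl)-8-hydroxy-8-methyl-3-oxononyl]-6-methyl-1,2-dioxan-3-yl]propanoate (both epimers at the phosphonate carbon)
Product: 23 aikupikoxide D, methyl (2S)-2-[(3S,6R)-6-(8-hydroxy-8-methyl-4-methylidene-3-oxononyl)-6-methyl-1,2-dioxan-3-yl]propanoate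
Conditions: CH2O (37% aq.), K2CO3, THF, 0 °C → rt
Reagents that add atoms: formaldehyde, C=O
Why: Horner–Wadsworth–Emmons olefination with formaldehyde: carbonate deprotonates only the doubly activated C10–H, and the adduct loses diethyl phosphate to give the 1,1-disubstituted enone, so both C10 epimers converge. The base is too weak to deprotonate α to the ester, so the β-peroxy ester should persist.

## Compound list

1 | geraniol, (2E)-3,7-dimethylocta-2,6-dien-1-ol | CC(C)=CCC/C(C)=C/CO | starting material
2 | [(2S,3S)-3-methyl-3-(4-methylpent-3-en-1-yl)oxiran-2-yl]methanol | OC[C@@H]1O[C@@]1(C)CCC=C(C)C | intermediate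
3 | tert-butyldimethyl{[(2S,3S)-3-methyl-3-(4-methylpent-3-en-1-yl)oxiran-2-yl]methoxy}silane | CC(C)(C)[Si](C)(C)OC[C@@H]1O[C@@]1(C)CCC=C(C)C | intermediate
4 | 5-{2-[(2S,3S)-3-{[(tert-butyldimethylsilyl)oxy]methyl}-2-methyloxiran-2-yl]ethyl}-3,3-dimethyl-1,2,4-trioxolane (secondary ozonide, both epimers at C5; not isolated) | CC(C)(C)[Si](C)(C)OC[C@@H]1O[C@@]1(C)CCC2OOC(C)(C)O2 | intermediate
5 | 3-[(2S,3S)-3-{[(tert-butyldimethylsilyl)oxy]methyl}-2-methyloxiran-2-yl]propanal | CC(C)(C)[Si](C)(C)OC[C@@H]1O[C@@]1(C)CCC=O | intermediate
6 | propanoyl chloride | CCC(Cl)=O | starting material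
7 | methylketene, prop-1-en-1-one (not isolated) | CC=C=O | intermediate
8 | (3S,4R)-4-{2-[(2S,3S)-3-{[(tert-butyldimethylsilyl)oxy]methyl}-2-methyloxiran-2-yl]ethyl}-3-methyloxetan-2-one | CC(C)(C)[Si](C)(C)OC[C@@H]1O[C@@]1(C)CC[C@H]2OC(=O)[C@H]2C | intermediate
9 | (3S,4R)-4-{2-[(2S,3S)-3-(hydroxymethyl)-2-methyloxiran-2-yl]ethyl}-3-methyloxetan-2-one | OC[C@@H]1O[C@@]1(C)CC[C@H]2OC(=O)[C@H]2C | intermediate
10 | (3S,4R)-4-[(3R,4S)-3-hydroperoxy-4,5-dihydroxy-3-methylpentyl]-3-methyloxetan-2-one | OC[C@H](O)[C@](C)(OO)CC[C@H]1OC(=O)[C@H]1C | intermediate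
11 | (2S)-2-[(3S,6R)-6-[(1S)-1,2-dihydroxyethyl]-6-methyl-1,2-dioxan-3-yl]propanoic acid | OC[C@H](O)[C@@]1(C)CC[C@@H]([C@H](C)C(O)=O)OO1 | intermediate
12 | methyl (2S)-2-[(3S,6R)-6-[(1S)-1,2-dihydroxyethyl]-6-methyl-1,2-dioxan-3-yl]propanoate | OC[C@H](O)[C@@]1(C)CC[C@@H]([C@H](C)C(=O)OC)OO1 | intermediate
13 | methyl (2S)-2-[(3S,6R)-6-formyl-6-methyl-1,2-dioxan-3-yl]propanoate | O=C[C@@]1(C)CC[C@@H]([C@H](C)C(=O)OC)OO1 | intermediate
14 | ethyl 5-bromopentanoate | CCOC(=O)CCCCBr | starting material
15 | ethyl 5-(diethoxyphosphoryl)pentanoate | CCOC(=O)CCCCP(=O)(OCC)OCC | intermediate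
16 | diethyl (5-hydroxy-5-methylhexyl)phosphonate | CC(C)(O)CCCCP(=O)(OCC)OCC | intermediate
17 | 2-chloro-N-methoxy-N-methylacetamide | CON(C)C(=O)CCl | starting material
18 | diethyl (1-chloro-7-hydroxy-7-methyl-2-oxooctan-3-yl)phosphonate (racemic) | CC(C)(O)CCCC(C(=O)CCl)P(=O)(OCC)OCC | intermediate
19 | [3-(diethoxyphosphoryl)-7-hydroxy-7-methyl-2-oxooctyl]triphenylphosphonium chloride (racemic; not isolated) | CC(C)(O)CCCC(C(=O)C[P+](c1ccccc1)(c1ccccc1)c1ccccc1)P(=O)(OCC)OCC.[Cl-] | intermediate
20 | diethyl [7-hydroxy-7-methyl-2-oxo-1-(triphenyl-λ5-phosphanylidene)octan-3-yl]phosphonate (racemic) | CC(C)(O)CCCC(C(=O)C=P(c1ccccc1)(c1ccccc1)c1ccccc1)P(=O)(OCC)OCC | intermediate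
21 | methyl (2S)-2-[(3S,6R)-6-[(1E)-4-(diethoxyphosphoryl)-8-hydroxy-8-methyl-3-oxonon-1-en-1-yl]-6-methyl-1,2-dioxan-3-yl]propanoate (both epimers at the phosphonate carbon) | CC(C)(O)CCCC(C(=O)/C=C/[C@@]1(C)CC[C@@H]([C@H](C)C(=O)OC)OO1)P(=O)(OCC)OCC | intermediate
22 | methyl (2S)-2-[(3S,6R)-6-[4-(diethoxyphosphoryl)-8-hydroxy-8-methyl-3-oxononyl]-6-methyl-1,2-dioxan-3-yl]propanoate (both epimers at the phosphonate carbon) | CC(C)(O)CCCC(C(=O)CC[C@@]1(C)CC[C@@H]([C@H](C)C(=O)OC)OO1)P(=O)(OCC)OCC | intermediate
23 | aikupikoxide D, methyl (2S)-2-[(3S,6R)-6-(8-hydroxy-8-methyl-4-methylidene-3-oxononyl)-6-methyl-1,2-dioxan-3-yl]propanoate | C=C(CCCC(C)(C)O)C(=O)CC[C@@]1(C)CC[C@@H]([C@H](C)C(=O)OC)OO1 | target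

## Step count and least certain steps

Total step count: 16. Longest linear sequence: 12 steps (1 to 23 through steps 1–9 and 14–16). The side-chain branch from 14 is 4 steps (steps 10–13) before the union in step 14.

**Step 7 (key step).** Most likely failure: alkyl–oxygen cleavage at the secondary, β-branched C3 is too slow. Intermolecular attack of the peroxide anion on the lactone carbonyl (perester oligomers) or base-induced fragmentation of the β-hydroxy hydroperoxide across C6–C7 could then take over; participation of the C7 hydroxyl to form a tetrahydropyran is a lesser concern.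

Fallback, by known sulfonate chemistry, from 8 back to 12:
- Methanolysis of the lactone of 8 at the acyl carbon (MeOH, Et3N, 0 °C; C3 retained) gives methyl (2S,3R)-5-[(2S,3S)-3-{[(tert-butyldimethylsilyl)oxy]methyl}-2-methyloxiran-2-yl]-3-hydroxy-2-methylpentanoate F1.
- MsCl and Et3N convert it into the C3 methanesulfonate F2.
- Buffered Bu4NF frees the epoxy alcohol F3.
- Perhydrolysis as in step 6 gives the hydroperoxy diol mesylate F4.
- Cs2CO3 in DMF (or KOt-Bu with 18-crown-6) closes the dioxane by 6-exo-tet displacement of the mesylate with inversion at C3, giving 12 directly.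

The price is one extra step and the risk of E1cB loss of the β-mesylate.

**Step 6.** Most likely failure: the strained lactone does not survive acidic H2O2 (acyl perhydrolysis), or the activated epoxide ionises at C6 so that configuration is lost. Ethereal H2O2 is also the main handling hazard. It should be prepared and used cold on small scale, and removed by aqueous washing before any concentration.

Fallback, which moves the perhydrolysis to the start where no lactone exists, from 2 back to 10:
- Perhydrolysis of 2 under the conditions of step 6 gives (2S,3R)-3-hydroperoxy-3,7-dimethyloct-6-ene-1,2-diol F5.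
- Et3SiCl and imidazole give the tris(triethylsilyl) derivative F6 (one silyl peroxide, two silyl ethers).
- Ozonolysis in the presence of pyridine (no reductant) gives the aldehyde F7.
- The cyclocondensation of step 4 gives the lactone F8.
- HF·pyridine buffered with pyridine removes all three silyl groups to give 10.

**Step 4.** Most likely failure: LiClO4 activates the tertiary epoxide (rearrangement or chloride opening), or the extra Lewis-basic oxygens disturb the organised transition state and erode catalyst control.

Fallback, which builds the lactone before the epoxide, from 1 back to 9: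
- Silylation of 1 gives tert-butyl{[(2E)-3,7-dimethylocta-2,6-dien-1-yl]oxy}dimethylsilane F9.
- Ozonolysis with one equivalent of ozone, selective for the more electron-rich distal alkene, gives (4E)-6-[(tert-butyldimethylsilyl)oxy]-4-methylhex-4-enal F10.
- The cyclocondensation gives the cis-lactone F11.
- HF·pyridine gives the allylic alcohol F12.
- Sharpless epoxidation with L-(+)-diethyl tartrate then gives 9.

**Step 14.** Most likely failure: the stabilised ylide adds too slowly to the neopentyl-type α-peroxy aldehyde, so that prolonged heating degrades the peroxide aldehyde.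

Fallback with a more reactive ylide, from 13 back to 22:
- Wittig reaction of 13 with the ylide from (1,3-dioxolan-2-ylmethyl)triphenylphosphonium bromide and KOt-Bu at −78 °C gives the alkenyl dioxolane F13.
- Diimide gives the saturated acetal F14.
- Mild aqueous acid (pyridinium p-toluenesulfonate, wet acetone) gives the C9 aldehyde F15.
- Addition of dilithiated 16 at −78 °C gives the β-hydroxy phosphonate F16.
- Dess–Martin periodinane oxidises it to 22.

## Further compounds

F1 | step 7 | methyl (2S,3R)-5-[(2S,3S)-3-{[(tert-butyldimethylsilyl)oxy]methyl}-2-methyloxiran-2-yl]-3-hydroxy-2-methylpentanoate | CC(C)(C)[Si](C)(C)OC[C@@H]1O[C@@]1(C)CC[C@@H](O)[C@H](C)C(=O)OC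
F2 | step 7 | methyl (2S,3R)-5-[(2S,3S)-3-{[(tert-butyldimethylsilyl)oxy]methyl}-2-methyloxiran-2-yl]-3-(methanesulfonyloxy)-2-methylpentanoate | CC(C)(C)[Si](C)(C)OC[C@@H]1O[C@@]1(C)CC[C@@H](OS(C)(=O)=O)[C@H](C)C(=O)OC
F3 | step 7 | methyl (2S,3R)-5-[(2S,3S)-3-(hydroxymethyl)-2-methyloxiran-2-yl]-3-(methanesulfonyloxy)-2-methylpentanoate | OC[C@@H]1O[C@@]1(C)CC[C@@H](OS(C)(=O)=O)[C@H](C)C(=O)OC
F4 | step 7 | methyl (2S,3R,6R,7S)-6-hydroperoxy-7,8-dihydroxy-3-(methanesulfonyloxy)-2,6-dimethyloctanoate | OC[C@H](O)[C@](C)(OO)CC[C@@H](OS(C)(=O)=O)[C@H](C)C(=O)OC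
F5 | step 6 | (2S,3R)-3-hydroperoxy-3,7-dimethyloct-6-ene-1,2-diol | OC[C@H](O)[C@](C)(OO)CCC=C(C)C
F6 | step 6 | (2S,3R)-3,7-dimethyl-1,2-bis(triethylsilyloxy)-3-(triethylsilylperoxy)oct-6-ene | CC[Si](CC)(CC)OC[C@H](O[Si](CC)(CC)CC)[C@](C)(OO[Si](CC)(CC)CC)CCC=C(C)C
F7 | step 6 | (4R,5S)-4-methyl-5,6-bis(triethylsilyloxy)-4-(triethylsilylperoxy)hexanal | CC[Si](CC)(CC)OC[C@H](O[Si](CC)(CC)CC)[C@](C)(OO[Si](CC)(CC)CC)CCC=O
F8 | step 6 | (3S,4R)-3-methyl-4-[(3R,4S)-3-methyl-4,5-bis(triethylsilyloxy)-3-(triethylsilylperoxy)pentyl]oxetan-2-one | CC[Si](CC)(CC)OC[C@H](O[Si](CC)(CC)CC)[C@](C)(OO[Si](CC)(CC)CC)CC[C@H]1OC(=O)[C@H]1C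
F9 | step 4 | tert-butyl{[(2E)-3,7-dimethylocta-2,6-dien-1-yl]oxy}dimethylsilane | CC(C)=CCC/C(C)=C/CO[Si](C)(C)C(C)(C)C
F10 | step 4 | (4E)-6-[(tert-butyldimethylsilyl)oxy]-4-methylhex-4-enal | O=CCC/C(C)=C/CO[Si](C)(C)C(C)(C)C
F11 | step 4 | (3S,4R)-4-[(3E)-5-[(tert-butyldimethylsilyl)oxy]-3-methylpent-3-en-1-yl]-3-methyloxetan-2-one | CC(C)(C)[Si](C)(C)OC/C=C(C)/CC[C@H]1OC(=O)[C@H]1C
F12 | step 4 | (3S,4R)-4-[(3E)-5-hydroxy-3-methylpent-3-en-1-yl]-3-methyloxetan-2-one | OC/C=C(C)/CC[C@H]1OC(=O)[C@H]1C
F13 | step 14 | methyl (2S)-2-[(3S,6R)-6-[2-(1,3-dioxolan-2-yl)ethenyl]-6-methyl-1,2-dioxan-3-yl]propanoate (alkene isomers) | C(=C[C@@]1(C)CC[C@@H]([C@H](C)C(=O)OC)OO1)C2OCCO2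
F14 | step 14 | methyl (2S)-2-[(3S,6R)-6-[2-(1,3-dioxolan-2-yl)ethyl]-6-methyl-1,2-dioxan-3-yl]propanoate | C(C[C@@]1(C)CC[C@@H]([C@H](C)C(=O)OC)OO1)C2OCCO2
F15 | step 14 | methyl (2S)-2-[(3S,6R)-6-methyl-6-(3-oxopropyl)-1,2-dioxan-3-yl]propanoate | O=CCC[C@@]1(C)CC[C@@H]([C@H](C)C(=O)OC)OO1
F16 | step 14 | methyl (2S)-2-[(3S,6S)-6-[4-(diethoxyphosphoryl)-3,8-dihydroxy-8-methylnonyl]-6-methyl-1,2-dioxan-3-yl]propanoate (diastereomer mixture at the carbinol and phosphonate carbons) | CC(C)(O)CCCC(C(O)CC[C@@]1(C)CC[C@@H]([C@H](C)C(=O)OC)OO1)P(=O)(OCC)OCC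
A1 | alternative 1 | tert-butyl{[(2S,3E,5E)-9,9-dimethoxy-2,6-dimethylnona-3,5-dien-1-yl]oxy}diphenylsilane | COC(OC)CC/C(C)=C/C=C/[C@H](C)CO[Si](c1ccccc1)(c1ccccc1)C(C)(C)C
A2 | alternative 1 | (3S,6S)-6-(3,3-dimethoxypropyl)-6-methyl-3-{(2R)-1-[(tert-butyldiphenylsilyl)oxy]propan-2-yl}-3,6-dihydro-1,2-dioxine | COC(OC)CC[C@@]1(C)C=C[C@@H]([C@H](C)CO[Si](c2ccccc2)(c2ccccc2)C(C)(C)C)OO1
A3 | alternative 2 | [(2S,3S)-3-{(3S,4R)-5-[(tert-butyldiphenylsilyl)oxy]-3-[(2-methoxypropan-2-yl)peroxy]-4-methylpentyl}-3-methyloxiran-2-yl]methanol | OC[C@@H]1O[C@@]1(C)CC[C@H](OOC(C)(C)OC)[C@H](C)CO[Si](c2ccccc2)(c2ccccc2)C(C)(C)C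
A4 | alternative 2 | (1S)-1-[(3R,6S)-6-{(2R)-1-[(tert-butyldiphenylsilyl)oxy]propan-2-yl}-3-methyl-1,2-dioxan-3-yl]ethane-1,2-diol | OC[C@H](O)[C@@]1(C)CC[C@@H]([C@H](C)CO[Si](c2ccccc2)(c2ccccc2)C(C)(C)C)OO1
A5 | alternative 3 | methyl (2S,3S)-3-{[(3S)-6-[(tert-butyldiphenylsilyl)oxy]-3-methylhex-1-en-3-yl]peroxy}-2-methylpent-4-enoate | C=C[C@](C)(CCCO[Si](c1ccccc1)(c1ccccc1)C(C)(C)C)OO[C@@H](C=C)[C@H](C)C(=O)OC
A6 | alternative 3 | methyl (2S)-2-[(3S,6S)-6-{3-[(tert-butyldiphenylsilyl)oxy]propyl}-6-methyl-3,6-dihydro-1,2-dioxin-3-yl]propanoate | CC(C)(C)[Si](c1ccccc1)(c1ccccc1)OCCC[C@@]1(C)C=C[C@@H]([C@H](C)C(=O)OC)OO1
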